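**Plan**

- Target: (2S)-6-(3-hydroxy-3-methylbutyl)eriodictyol. Retrosynthesis first removes a temporary C3 benzyl ester and four O-benzyl groups, then cuts O1–C2 of ring C (oxa-Michael), C2=C3 (Knoevenagel, ring B aldehyde), C3–C4 (acetate aldol), C4–C4a (ortho-formylation) and the C6–CH2 bond of the side chain.
- Enabling feature: O1 on C8a is β to the C4 ketone through C2–C3, so ring C is the 6-endo oxa-Michael adduct of a 2-hydroxyaryl enone. C8a–O1 is also para to C6 while O5 and O7 flank C6, so the ring A phenol has a mirror plane through C6 and C8a; its two ortho carbons are equivalent and a 6- versus 8-alkyl problem cannot arise.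
- Forward: ring A (3,5-bis(benzyloxy)phenol) receives the prenyl chain by lithiation between the benzyloxy groups, the chain is hydrated, the ring is formylated and homologated to a β-ketoester, ring B is joined by Knoevenagel condensation, and ring C is closed last.
- Stereochemistry: C2 (S) is set by a cinchona-thiourea catalyst in the ring closure. The C3 ester that makes this possible is a benzyl ester, so it leaves as CO2 in the final hydrogenolysis and the tertiary alcohol never meets acid.

Key step: step 8

Assumption: the quinidine-derived thiourea is taken to deliver the 2S series; if the sense of induction is the reverse, its quinine-derived pseudoenantiomer is used instead. Compound 11 is used as its mixture of alkene isomers.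

**Step 1**
Reactants: 1 3,5-bis(benzyloxy)phenol
Product: 2 [3,5-bis(benzyloxy)phenoxy]tri(propan-2-yl)silane
Conditions: TIPSCl, imidazole, DMF, rt
Reagents that add atoms: chlorotri(propan-2-yl)silane (TIPSCl), CC(C)[Si](Cl)(C(C)C)C(C)C
Why: Phenol silylation; the bulky, non-coordinating silyl ether shields both of its ortho positions so that the next metalation can only occur between the two benzyloxy groups.

**Step 2**
Reactants: 2 [3,5-bis(benzyloxy)phenoxy]tri(propan-2-yl)silane
Product: 4 [3,5-bis(benzyloxy)-4-(3-methylbut-2-en-1-yl)phenoxy]tri(propan-2-yl)silane, via aryllithium 3 (not isolated)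
Conditions: n-BuLi, THF, 0 °C; then CuBr·SMe2 (10 mol%), prenyl bromide, −78 °C to rt
Reagents that add atoms: 1-bromo-3-methylbut-2-ene (prenyl bromide), CC(C)=CCBr
Why: Directed ortho-metalation at the carbon flanked by two alkoxy groups, followed by SN2 allylation of the hindered aryllithium at the primary carbon of the allylic bromide.

**Step 3**
Reactants: 4 [3,5-bis(benzyloxy)-4-(3-methylbut-2-en-1-yl)phenoxy]tri(propan-2-yl)silane
Product: 6 3,5-bis(benzyloxy)-4-(3-hydroxy-3-methylbutyl)phenol, via silyl ether alcohol 5 (not isolated)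
Conditions: Co(acac)2 (cat.), PhSiH3, O2 (1 atm), THF, rt; then argon purge, Bu4NF, 0 °C
Reagents that add atoms: dioxygen, O=O
Why: Mukaiyama hydration places the hydroxyl at the more substituted alkene carbon through the tertiary radical, and fluoride then cleaves the aryl silyl ether to give the mirror-symmetric phenol.

**Step 4**
Reactants: 6 3,5-bis(benzyloxy)-4-(3-hydroxy-3-methylbutyl)phenol
Product: 7 2,4-bis(benzyloxy)-6-hydroxy-3-(3-hydroxy-3-methylbutyl)benzaldehyde
Conditions: MgCl2, Et3N, paraformaldehyde, MeCN, reflux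
Reagents that add atoms: paraformaldehyde (as formaldehyde), C=O
Why: Casnati–Skattebøl ortho-formylation through the magnesium phenoxide is ortho-specific, and the two ortho carbons of 6 are equivalent, so a single aldehyde should form with its free hydroxyl para to the side chain.

**Step 5**
Reactants: 7 2,4-bis(benzyloxy)-6-hydroxy-3-(3-hydroxy-3-methylbutyl)benzaldehyde
Product: 8 benzyl 3-[2,4-bis(benzyloxy)-6-hydroxy-3-(3-hydroxy-3-methylbutyl)phenyl]-3-hydroxypropanoate (racemic)
Conditions: LiN(i-Pr)2 (3.5 equiv), benzyl acetate (3.5 equiv), THF, −78 °C; then 7; AcOH quench at −78 °C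
Reagents that add atoms: benzyl acetate, CC(=O)OCc1ccccc1
Why: Aldol addition of an ester lithium enolate to the aldehyde, the excess enolate first deprotonating the two hydroxyl groups; the new carbinol centre is racemic and is destroyed in step 6.

**Step 6**
Reactants: 8 benzyl 3-[2,4-bis(benzyloxy)-6-hydroxy-3-(3-hydroxy-3-methylbutyl)phenyl]-3-hydroxypropanoate
Product: 9 benzyl 3-[2,4-bis(benzyloxy)-6-hydroxy-3-(3-hydroxy-3-methylbutyl)phenyl]-3-oxopropanoate
Conditions: activated MnO2, CH2Cl2, rt
Reagents that add atoms: none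
Why: MnO2 oxidation is selective for the electron-rich benzylic secondary alcohol and should leave the tertiary alcohol, the phenol and the benzyl groups untouched.

**Step 7**
Reactants: 9 benzyl 3-[2,4-bis(benzyloxy)-6-hydroxy-3-(3-hydroxy-3-methylbutyl)phenyl]-3-oxopropanoate; 10 3,4-bis(benzyloxy)benzaldehyde
Product: 11 benzyl 2-[2,4-bis(benzyloxy)-6-hydroxy-3-(3-hydroxy-3-methylbutyl)benzoyl]-3-[3,4-bis(benzyloxy)phenyl]prop-2-enoate (mixture of alkene isomers)
Conditions: piperidine (cat.), AcOH (cat.), 4 Å MS, toluene, rt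
Reagents that add atoms: none
Why: Knoevenagel condensation of the active methylene with the ring B aldehyde under buffered amine catalysis, kept at room temperature so that the free phenol does not yet add to the new alkene.

**Step 8**
Reactants: 11 benzyl 2-[2,4-bis(benzyloxy)-6-hydroxy-3-(3-hydroxy-3-methylbutyl)benzoyl]-3-[3,4-bis(benzyloxy)phenyl]prop-2-enoate
Product: 12 benzyl (2S)-5,7-bis(benzyloxy)-2-[3,4-bis(benzyloxy)phenyl]-6-(3-hydroxy-3-methylbutyl)-4-oxo-3,4-dihydro-2H-chromene-3-carboxylate (C3 epimers and enol form)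
Conditions: quinidine-derived bifunctional thiourea [9-amino-9-deoxy-epi-quinidine N-3,5-bis(trifluoromethyl)phenyl thiourea] (10 mol%), toluene, −25 °C; cold filtration through silica
Reagents that add atoms: none
Why: The quinuclidine nitrogen of the catalyst takes up the proton of the only free phenol while the thiourea N–H pair binds the 1,3-dicarbonyl unit, so that the phenoxide oxygen adds to the β-carbon of the alkylidene and the resulting β-ketoester enol is protonated. The closest known reaction type is the cinchona-thiourea-catalysed intramolecular oxa-Michael addition of 2-hydroxyaryl alkylidene β-ketoesters to 4-oxochromane-3-carboxylates. Ring C closes in the 6-endo-trig mode by forming the O1–C2 bond. C2 is set under catalyst control, the chiral pocket of the quinidine scaffold exposing one face of the alkene to the tethered phenoxide, whereas C3 stays an equilibrating centre that is removed in step 9. The step needs enantioselectivity, which the two-point binding of the C3 ester secures, and regioselectivity for the 6-substituted chromanone, which is secured because O5 is benzylated and the free hydroxyl is the one para to the side chain. The low temperature and the absence of strong base should keep the retro-oxa-Michael pathway from eroding the configuration.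

**Step 9**
Reactants: 12 benzyl (2S)-5,7-bis(benzyloxy)-2-[3,4-bis(benzyloxy)phenyl]-6-(3-hydroxy-3-methylbutyl)-4-oxo-3,4-dihydro-2H-chromene-3-carboxylate
Product: 14 (2S)-2-(3,4-dihydroxyphenyl)-5,7-dihydroxy-6-(3-hydroxy-3-methylbutyl)-2,3-dihydro-4H-chromen-4-one, via β-keto acid 13 (not isolated)
Conditions: H2 (1 atm), 10% Pd/C, EtOAc–MeOH, rt; then argon, 40 °C
Reagents that add atoms: none
Why: Hydrogenolysis cleaves the four aryl benzyl ethers and the benzyl ester, and the free β-keto acid decarboxylates through its cyclic six-membered transition state under neutral conditions, so that C2 is not epimerised and the tertiary alcohol is not exposed to acid.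

**Compound list**

1 | 3,5-bis(benzyloxy)phenol | Oc1cc(OCc2ccccc2)cc(OCc2ccccc2)c1 | starting material
2 | [3,5-bis(benzyloxy)phenoxy]tri(propan-2-yl)silane | CC(C)[Si](Oc1cc(OCc2ccccc2)cc(OCc2ccccc2)c1)(C(C)C)C(C)C | intermediate
3 | [2,6-bis(benzyloxy)-4-(triisopropylsilyloxy)phenyl]lithium (formed in the flask) | [Li]c1c(OCc2ccccc2)cc(O[Si](C(C)C)(C(C)C)C(C)C)cc1OCc1ccccc1 | intermediate
4 | [3,5-bis(benzyloxy)-4-(3-methylbut-2-en-1-yl)phenoxy]tri(propan-2-yl)silane | CC(C)=CCc1c(OCc2ccccc2)cc(O[Si](C(C)C)(C(C)C)C(C)C)cc1OCc1ccccc1 | intermediate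
5 | 4-[2,6-bis(benzyloxy)-4-(triisopropylsilyloxy)phenyl]-2-methylbutan-2-ol (formed in the flask) | CC(C)(O)CCc1c(OCc2ccccc2)cc(O[Si](C(C)C)(C(C)C)C(C)C)cc1OCc1ccccc1 | intermediate
6 | 3,5-bis(benzyloxy)-4-(3-hydroxy-3-methylbutyl)phenol | CC(C)(O)CCc1c(OCc2ccccc2)cc(O)cc1OCc1ccccc1 | intermediate
7 | 2,4-bis(benzyloxy)-6-hydroxy-3-(3-hydroxy-3-methylbutyl)benzaldehyde | CC(C)(O)CCc1c(OCc2ccccc2)cc(O)c(C=O)c1OCc1ccccc1 | intermediate
8 | benzyl 3-[2,4-bis(benzyloxy)-6-hydroxy-3-(3-hydroxy-3-methylbutyl)phenyl]-3-hydroxypropanoate (racemic) | CC(C)(O)CCc1c(OCc2ccccc2)cc(O)c(C(O)CC(=O)OCc2ccccc2)c1OCc1ccccc1 | intermediate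
9 | benzyl 3-[2,4-bis(benzyloxy)-6-hydroxy-3-(3-hydroxy-3-methylbutyl)phenyl]-3-oxopropanoate | CC(C)(O)CCc1c(OCc2ccccc2)cc(O)c(C(=O)CC(=O)OCc2ccccc2)c1OCc1ccccc1 | intermediate
10 | 3,4-bis(benzyloxy)benzaldehyde | O=Cc1ccc(OCc2ccccc2)c(OCc2ccccc2)c1 | starting material
11 | benzyl 2-[2,4-bis(benzyloxy)-6-hydroxy-3-(3-hydroxy-3-methylbutyl)benzoyl]-3-[3,4-bis(benzyloxy)phenyl]prop-2-enoate (alkene isomers) | CC(C)(O)CCc1c(OCc2ccccc2)cc(O)c(C(=O)C(=Cc2ccc(OCc3ccccc3)c(OCc3ccccc3)c2)C(=O)OCc2ccccc2)c1OCc1ccccc1 | intermediate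
12 | benzyl (2S)-5,7-bis(benzyloxy)-2-[3,4-bis(benzyloxy)phenyl]-6-(3-hydroxy-3-methylbutyl)-4-oxo-3,4-dihydro-2H-chromene-3-carboxylate (C3 not defined) | CC(C)(O)CCc1c(OCc3ccccc3)cc2c(c1OCc1ccccc1)C(=O)C(C(=O)OCc1ccccc1)[C@@H](c1ccc(OCc3ccccc3)c(OCc3ccccc3)c1)O2 | intermediate
13 | (2S)-2-(3,4-dihydroxyphenyl)-5,7-dihydroxy-6-(3-hydroxy-3-methylbutyl)-4-oxo-3,4-dihydro-2H-chromene-3-carboxylic acid (formed in the flask; C3 not defined) | CC(C)(O)CCc1c(O)cc2c(c1O)C(=O)C(C(=O)O)[C@@H](c1ccc(O)c(O)c1)O2 | intermediate
14 | (2S)-2-(3,4-dihydroxyphenyl)-5,7-dihydroxy-6-(3-hydroxy-3-methylbutyl)-2,3-dihydro-4H-chromen-4-one | CC(C)(O)CCc1c(O)cc2c(c1O)C(=O)C[C@@H](c1ccc(O)c(O)c1)O2 | target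

**Totals**

Total step count: 9. Longest linear sequence: 9 steps (1 to 14); aldehyde 10 is bought.

**Steps most likely to fail**

Step 8. The facial selectivity may be insufficient, or the addition slow, for a benzoyl group carrying two ortho substituents and a benzyl instead of a bulkier ester; the configuration may also erode by retro-oxa-Michael opening. The fallback sets out from 9 and comes back at 12. Compound 9 would be condensed with N,N-dimethylformamide dimethyl acetal (toluene, 80 °C) to benzyl 5,7-bis(benzyloxy)-6-(3-hydroxy-3-methylbutyl)-4-oxo-4H-chromene-3-carboxylate F1, in which ring C is closed through the same single free phenol but without a stereocentre. A Hayashi–Miyaura 1,4-addition of 3,4-bis(benzyloxy)phenylboronic acid ([Rh(C2H4)2Cl]2, chiral diene ligand, aq. KOH, dioxane) would then set C2 under ligand control and give 12, from which step 9 follows.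

Step 7. The phenoxide may close the ring prematurely under the amine catalyst, giving racemic material, or may lactonise onto the benzyl ester; the electron-rich aldehyde may also condense slowly. The fallback sets out from 9 and comes back at 11. The phenol of 9 would be silylated (TBSCl, imidazole, DMF) to benzyl 3-[2,4-bis(benzyloxy)-6-(tert-butyldimethylsilyloxy)-3-(3-hydroxy-3-methylbutyl)phenyl]-3-oxopropanoate F2. This can be condensed with 10 under forcing conditions (piperidinium acetate, benzene, reflux with water removal) to benzyl 2-[2,4-bis(benzyloxy)-6-(tert-butyldimethylsilyloxy)-3-(3-hydroxy-3-methylbutyl)benzoyl]-3-[3,4-bis(benzyloxy)phenyl]prop-2-enoate F3. Desilylation under non-basic conditions (HF·pyridine, THF, 0 °C) would release 11 without generating a phenoxide.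

Step 2. Metalation may take place at a benzylic CH2 of a benzyl ether (with Wittig rearrangement) or next to the silyloxy group, and the allylation may go partly SN2′. The fallback sets out from 1 and comes back at 6, with no organolithium. Vilsmeier–Haack formylation of 1 (POCl3, DMF) para to the hydroxyl would give 2,6-bis(benzyloxy)-4-hydroxybenzaldehyde F4, separated from its ortho isomer. Wittig olefination with 1-(triphenylphosphoranylidene)propan-2-one (toluene, reflux) would give (E)-4-[2,6-bis(benzyloxy)-4-hydroxyphenyl]but-3-en-2-one F5. Alkene hydrogenation that spares benzyl ethers (H2, RhCl(PPh3)3, benzene) would give 4-[2,6-bis(benzyloxy)-4-hydroxyphenyl]butan-2-one F6, and excess MeMgBr (THF, 0 °C) would convert the ketone into the tertiary alcohol 6.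

**Further compounds**

F1 | step 8 | benzyl 5,7-bis(benzyloxy)-6-(3-hydroxy-3-methylbutyl)-4-oxo-4H-chromene-3-carboxylate | CC(C)(O)CCc1c(OCc3ccccc3)cc2OC=C(C(=O)OCc3ccccc3)C(=O)c2c1OCc1ccccc1
F2 | step 7 | benzyl 3-[2,4-bis(benzyloxy)-6-(tert-butyldimethylsilyloxy)-3-(3-hydroxy-3-methylbutyl)phenyl]-3-oxopropanoate | CC(C)(O)CCc1c(OCc2ccccc2)cc(O[Si](C)(C)C(C)(C)C)c(C(=O)CC(=O)OCc2ccccc2)c1OCc1ccccc1
F3 | step 7 | benzyl 2-[2,4-bis(benzyloxy)-6-(tert-butyldimethylsilyloxy)-3-(3-hydroxy-3-methylbutyl)benzoyl]-3-[3,4-bis(benzyloxy)phenyl]prop-2-enoate | CC(C)(O)CCc1c(OCc2ccccc2)cc(O[Si](C)(C)C(C)(C)C)c(C(=O)C(=Cc2ccc(OCc3ccccc3)c(OCc3ccccc3)c2)C(=O)OCc2ccccc2)c1OCc1ccccc1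
F4 | step 2 | 2,6-bis(benzyloxy)-4-hydroxybenzaldehyde | O=Cc1c(OCc2ccccc2)cc(O)cc1OCc1ccccc1
F5 | step 2 | (E)-4-[2,6-bis(benzyloxy)-4-hydroxyphenyl]but-3-en-2-one | CC(=O)/C=C/c1c(OCc2ccccc2)cc(O)cc1OCc1ccccc1
F6 | step 2 | 4-[2,6-bis(benzyloxy)-4-hydroxyphenyl]butan-2-one | CC(=O)CCc1c(OCc2ccccc2)cc(O)cc1OCc1ccccc1
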